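**Assumption:** the target SMILES has no stereodescriptor and no stereocentre, and the biaryl axis is unspecified, so no stereocontrol is needed; the sp3 centres of the intermediates are uncontrolled and are all erased in the last step.

## Retrosynthetic overview

- The target is a 4-aryl-3-benzyl-2-naphthol. Its C1–C8a bond (naphthalene numbering) is cut so that the α-carbon of a ketone acts as an electrophile, an α-acyl thionium ion (enolonium equivalent) from a β-keto sulfoxide, toward the electron-rich trioxygenated ring; loss of thiophenol then aromatises.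
- The β-keto sulfoxide comes from the methyl ketone by C-sulfinylation of its methyl enolate.
- The methyl ketone comes from Friedel–Crafts conjugate addition of 2,6-dimethoxyphenol (C4–C4a bond) to an α-benzyl enone, itself from acid aldol condensation of zingerone with 4-hydroxy-2-methoxybenzaldehyde (C3–C4 bond).
- Ring order: the three benzene rings are bought intact; the only ring made is the naphthol carbocycle (ring B), closed last onto ring A. No protecting groups are used.

## Route

Step 1
Reactants: 1 zingerone [4-(4-hydroxy-3-methoxyphenyl)butan-2-one]; 2 4-hydroxy-2-methoxybenzaldehyde; 3 2,6-dimethoxyphenol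
Product: 5 3-(4-hydroxy-3-methoxybenzyl)-4-(4-hydroxy-2-methoxyphenyl)-4-(4-hydroxy-3,5-dimethoxyphenyl)butan-2-one (racemic diastereomer mixture), via benzylidene enone 4 (not isolated)
Conditions: 1 (1.2 equiv), 2 (1.0 equiv), AcOH saturated with HCl gas, 0 °C to rt, 16 h; then 3 (3 equiv), 40 °C, 12 h
Reagents that add atoms: none
Why: Acid-catalysed crossed aldol condensation of a methyl ketone occurs at the more substituted α-carbon to give the (E)-enone 4, whose O-protonated form is a cation stabilised by the p-hydroxy-o-methoxyphenyl group and is trapped at C4 by the para position of 2,6-dimethoxyphenol (Friedel–Crafts conjugate addition); the two new stereocentres form without control and are destroyed in step 3.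

Step 2
Reactants: 5 3-(4-hydroxy-3-methoxybenzyl)-4-(4-hydroxy-2-methoxyphenyl)-4-(4-hydroxy-3,5-dimethoxyphenyl)butan-2-one; 6 methyl benzenesulfinate
Product: 7 3-(4-hydroxy-3-methoxybenzyl)-4-(4-hydroxy-2-methoxyphenyl)-4-(4-hydroxy-3,5-dimethoxyphenyl)-1-(phenylsulfinyl)butan-2-one (diastereomer mixture)
Conditions: LiN(SiMe3)2 (5.5 equiv), THF, −78 to −40 °C; then 6 (1.5 equiv), −78 to 0 °C; 1 M aq. HCl quench
Reagents that add atoms: methyl benzenesulfinate (6), COS(=O)c1ccccc1
Why: Claisen-type C-sulfinylation, in which the three phenols are first deprotonated, the bulky amide then removes a proton kinetically from the unhindered C1 methyl rather than the congested C3–H, and the enolate attacks sulfur of the sulfinate ester with loss of methoxide, the acidic β-keto sulfoxide being held as its enolate until the quench; the sulfur and carbon stereocentres are irrelevant.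

Step 3
Reactants: 7 3-(4-hydroxy-3-methoxybenzyl)-4-(4-hydroxy-2-methoxyphenyl)-4-(4-hydroxy-3,5-dimethoxyphenyl)-1-(phenylsulfinyl)butan-2-one
Product: 10 4-(4-hydroxy-2-methoxyphenyl)-3-(4-hydroxy-3-methoxybenzyl)-6,8-dimethoxynaphthalene-2,7-diol (target), via α-acyl thionium ion 8 (not isolated), via 1-phenylthio-2-tetralone 9 (not isolated)
Conditions: TsOH (anhydrous, 2 equiv), 4 Å MS, MeCN, 50 °C then 80 °C, N2 sweep
Reagents that add atoms: none
Why: Acid-promoted Pummerer ionisation turns the normally nucleophilic ketone α-carbon into the electrophilic α-acyl thionium ion 8 (a sulfur-stabilised enolonium equivalent), which closes a six-membered ring by Friedel–Crafts attack of the ring A carbon that is ortho and para to the two methoxy groups to give 9, and enolisation plus acid-induced loss of PhSH from that doubly activated benzylic carbon aromatises ring B and erases every stereocentre.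

## Compound list

1 | zingerone, 4-(4-hydroxy-3-methoxyphenyl)butan-2-one | CC(=O)CCc1ccc(O)c(OC)c1 | starting material
2 | 4-hydroxy-2-methoxybenzaldehyde | COc1cc(O)ccc1C=O | starting material
3 | 2,6-dimethoxyphenol | COc1cccc(OC)c1O | starting material
4 | (E)-3-(4-hydroxy-3-methoxybenzyl)-4-(4-hydroxy-2-methoxyphenyl)but-3-en-2-one | CC(=O)/C(Cc1ccc(O)c(OC)c1)=C/c1ccc(O)cc1OC | intermediate
5 | 3-(4-hydroxy-3-methoxybenzyl)-4-(4-hydroxy-2-methoxyphenyl)-4-(4-hydroxy-3,5-dimethoxyphenyl)butan-2-one, racemic diastereomer mixture | CC(=O)C(Cc1ccc(O)c(OC)c1)C(c1ccc(O)cc1OC)c1cc(OC)c(O)c(OC)c1 | intermediate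
6 | methyl benzenesulfinate | COS(=O)c1ccccc1 | starting material
7 | 3-(4-hydroxy-3-methoxybenzyl)-4-(4-hydroxy-2-methoxyphenyl)-4-(4-hydroxy-3,5-dimethoxyphenyl)-1-(phenylsulfinyl)butan-2-one, diastereomer mixture | O=C(CS(=O)c1ccccc1)C(Cc1ccc(O)c(OC)c1)C(c1ccc(O)cc1OC)c1cc(OC)c(O)c(OC)c1 | intermediate
8 | α-acyl thionium ion (S-phenyl, tosylate counter-ion) derived from 7 | O=C(C=[S+]c1ccccc1)C(Cc1ccc(O)c(OC)c1)C(c1ccc(O)cc1OC)c1cc(OC)c(O)c(OC)c1.Cc1ccc(S(=O)(=O)[O-])cc1 | intermediate
9 | 7-hydroxy-3-(4-hydroxy-3-methoxybenzyl)-4-(4-hydroxy-2-methoxyphenyl)-6,8-dimethoxy-1-(phenylsulfanyl)-3,4-dihydronaphthalen-2(1H)-one, diastereomer mixture | O=C1C(Sc2ccccc2)c2c(OC)c(O)c(OC)cc2C(c2ccc(O)cc2OC)C1Cc1ccc(O)c(OC)c1 | intermediate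
10 | 4-(4-hydroxy-2-methoxyphenyl)-3-(4-hydroxy-3-methoxybenzyl)-6,8-dimethoxynaphthalene-2,7-diol | COc1cc(Cc2c(O)cc3c(OC)c(O)c(OC)cc3c2-c2ccc(O)cc2OC)ccc1O | target

## Step count and risks

Total step count: 3. Longest linear sequence: 3.

The three steps most likely to fail, most risky first:

**Step 3.** Three things can go wrong:
- the thionium ion can close instead onto the guaiacyl ring of the benzyl group (also a six-membered ring, but activated by only one methoxy group);
- it can attack ring A ipso, para to the free OH;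
- the thiophenol set free can reduce unreacted sulfoxide, which is why the temperature is staged.

The fallback sets out from 7 and removes the thiol before ring closure. Pummerer rearrangement of 7 in aqueous acid (HCl, DMSO/H2O, rt) followed by stripping of thiophenol with Cu(OAc)2 gives the α-keto aldehyde 3-(4-hydroxy-3-methoxybenzyl)-4-(4-hydroxy-2-methoxyphenyl)-4-(4-hydroxy-3,5-dimethoxyphenyl)-2-oxobutanal F4. Its aldehyde carbon is closed onto ring A by Lewis-acid hydroxyalkylation (Sc(OTf)3 10 mol %, (CF3)2CHOH, 40 °C). This gives 1,7-dihydroxy-3-(4-hydroxy-3-methoxybenzyl)-4-(4-hydroxy-2-methoxyphenyl)-6,8-dimethoxy-3,4-dihydronaphthalen-2(1H)-one F5. Warming F5 with TsOH dehydrates it, and the fallback comes back to the route at 10.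

**Step 2.** The tetra-anion of 5 may be poorly soluble, or the enolate may form unselectively. The fallback sets out from 5 and avoids strong base. Pyrrolidine-catalysed enamine α-sulfenylation at the methyl group with N-(phenylthio)succinimide (MeCN, rt) gives 3-(4-hydroxy-3-methoxybenzyl)-4-(4-hydroxy-2-methoxyphenyl)-4-(4-hydroxy-3,5-dimethoxyphenyl)-1-(phenylsulfanyl)butan-2-one F3. Chemoselective oxidation at sulfur (H2O2 1.1 equiv, (CF3)2CHOH, rt) then comes back to the route at 7.

**Step 1.** The aldol may give some condensation at the methyl group, and the cation of 4 may oligomerise before 3 is added. The fallback sets out from 2 and fixes the regiochemistry with a β-keto acid. Ethyl acetoacetate is reductively alkylated with vanillin (L-proline, Hantzsch ester, EtOH) to ethyl 2-(4-hydroxy-3-methoxybenzyl)-3-oxobutanoate F1. Cold saponification (KOH, H2O, 0 °C) gives 2-(4-hydroxy-3-methoxybenzyl)-3-oxobutanoic acid F2. Decarboxylative Knoevenagel condensation of F2 with 2 (piperidine, pyridine, 50 °C) can only give the branched enone. The fallback comes back to the route at 4, which is then isolated and arylated with 3 (TfOH 10 mol %, (CF3)2CHOH, rt) to give 5.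

## Further compounds

F1 | step 1 | ethyl 2-(4-hydroxy-3-methoxybenzyl)-3-oxobutanoate | CCOC(=O)C(Cc1ccc(O)c(OC)c1)C(C)=O
F2 | step 1 | 2-(4-hydroxy-3-methoxybenzyl)-3-oxobutanoic acid | CC(=O)C(Cc1ccc(O)c(OC)c1)C(=O)O
F3 | step 2 | 3-(4-hydroxy-3-methoxybenzyl)-4-(4-hydroxy-2-methoxyphenyl)-4-(4-hydroxy-3,5-dimethoxyphenyl)-1-(phenylsulfanyl)butan-2-one | O=C(CSc1ccccc1)C(Cc1ccc(O)c(OC)c1)C(c1ccc(O)cc1OC)c1cc(OC)c(O)c(OC)c1
F4 | step 3 | 3-(4-hydroxy-3-methoxybenzyl)-4-(4-hydroxy-2-methoxyphenyl)-4-(4-hydroxy-3,5-dimethoxyphenyl)-2-oxobutanal | O=CC(=O)C(Cc1ccc(O)c(OC)c1)C(c1ccc(O)cc1OC)c1cc(OC)c(O)c(OC)c1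
F5 | step 3 | 1,7-dihydroxy-3-(4-hydroxy-3-methoxybenzyl)-4-(4-hydroxy-2-methoxyphenyl)-6,8-dimethoxy-3,4-dihydronaphthalen-2(1H)-one | O=C1C(O)c2c(OC)c(O)c(OC)cc2C(c2ccc(O)cc2OC)C1Cc1ccc(O)c(OC)c1
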